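**Strategy**

The route rests on cutting the C5–C6 bond, where C6 is at once the allylic carbinol carbon next to the Z-C4=C5 alkene of the ten-membered ring and the alkoxy carbon of the γ-lactone (O–C6–C7–C11–C12). An open-chain Z-alkenyl iodide (C5) bearing a C6 aldehyde, with every other stereocentre, both esters and a C12 methyl ester in place, undergoes a Nozaki–Hiyama–Kishi addition that closes the carbocycle and sets C6; the resulting C6 chromium alkoxide then closes the lactone on C12 in the same flask. The precursor is assembled by a Z-selective Wittig union and an indium Barbier allylation that sets C7 and C8.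

Key step: step 22

Remark: atom labels follow germacranolide numbering (ring C1–C10 with C1=C10 and C4=C5, C14 on C10, C15 on C4, lactone O–C6 and C7–C11(=C13)–C12); compounds 1, 2, 8, 20, 24 and 29 are taken as purchasable.

**Route**

Step 1
Reactants: 1 3-chloropropanoyl chloride; 2 bis(trimethylsilyl)acetylene
Product: 3 5-chloro-1-(trimethylsilyl)pent-1-yn-3-one
Conditions: AlCl3, CH2Cl2, 0 °C
Reagents that add atoms: none
Why: Friedel–Crafts-type ipso-acylation of the alkynylsilane by the acylium complex should stop after one silyl group because the ynone formed is deactivated.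

Step 2
Reactants: 3 5-chloro-1-(trimethylsilyl)pent-1-yn-3-one
Product: 4 (3S)-5-chloro-1-(trimethylsilyl)pent-1-yn-3-ol
Conditions: Ru[(S,S)-TsNCH(Ph)CH(Ph)NH](p-cymene) (1 mol%), i-PrOH, rt
Reagents that add atoms: none
Why: Noyori asymmetric transfer hydrogenation of an alkynyl alkyl ketone, in which the (S,S)-catalyst (the enantiomer that gives (S)-propargylic alcohols) should set C3 under base-free conditions that spare the β-chloride.

Step 3
Reactants: 4 (3S)-5-chloro-1-(trimethylsilyl)pent-1-yn-3-ol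
Product: 5 (3S)-3-(tert-butyldimethylsilyloxy)-5-chloro-1-(trimethylsilyl)pent-1-yne
Conditions: TBSCl, imidazole, DMF, rt
Reagents that add atoms: tert-butyldimethylsilyl chloride, CC(C)(C)[Si](C)(C)Cl
Why: Standard silylation masks the C3 hydroxyl so that no alkoxide interferes with the ylide chemistry of step 6.

Step 4
Reactants: 5 (3S)-3-(tert-butyldimethylsilyloxy)-5-chloro-1-(trimethylsilyl)pent-1-yne
Product: 7 [(3S)-3-(tert-butyldimethylsilyloxy)-5-(trimethylsilyl)pent-4-yn-1-yl]triphenylphosphonium iodide, via alkyl iodide 6 (not isolated)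
Conditions: NaI, PPh3, MeCN, reflux
Reagents that add atoms: sodium iodide, [Na+].[I-]; triphenylphosphine, c1ccc(cc1)P(c1ccccc1)c1ccccc1
Why: Finkelstein exchange in the flask followed by SN2 quaternisation of PPh3 at the unhindered primary carbon should give the salt, both silyl groups being inert to these neutral conditions.

Step 5
Reactants: 8 methyl (4S)-2,2-dimethyl-1,3-dioxolane-4-carboxylate
Product: 10 1-[(4S)-2,2-dimethyl-1,3-dioxolan-4-yl]ethan-1-one, via Weinreb amide 9 (not isolated)
Conditions: MeNHOMe·HCl, i-PrMgCl, THF, −20 °C; then MeMgBr, −20 to 0 °C; aq. NH4Cl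
Reagents that add atoms: methylmagnesium bromide, C[Mg]Br
Why: One-flask Weinreb ketone synthesis, in which the chelated tetrahedral adduct stops the Grignard addition at the ketone and the chiral-pool centre (future C9) is not enolised at low temperature.

Step 6
Reactants: 7 phosphonium iodide; 10 1-[(4S)-2,2-dimethyl-1,3-dioxolan-4-yl]ethan-1-one
Product: 12 (4R)-4-[(2Z,5S)-5-(tert-butyldimethylsilyloxy)-7-(trimethylsilyl)hept-2-en-6-yn-2-yl]-2,2-dimethyl-1,3-dioxolane, via phosphorus ylide 11 (not isolated)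
Conditions: NaN(SiMe3)2, THF, −78 to 0 °C; then 10, −78 °C to rt
Reagents that add atoms: none
Why: Wittig olefination of an α-alkoxy methyl ketone with a non-stabilised ylide under lithium-free conditions (the Z-selective variant for trisubstituted allylic ethers) should place the new chain cis to the oxygenated carbon and so give the Z-C1=C10 alkene.

Step 7
Reactants: 12 silylated enyne acetonide
Product: 13 (3S,5Z)-6-[(4R)-2,2-dimethyl-1,3-dioxolan-4-yl]hept-5-en-1-yn-3-ol
Conditions: Bu4NF, THF, 0 °C to rt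
Reagents that add atoms: none
Why: Fluoride-mediated desilylation should cleave the alkynyl C–Si bond and the O–Si bond in one operation, leaving the acetonide untouched.

Step 8
Reactants: 13 (3S,5Z)-6-[(4R)-2,2-dimethyl-1,3-dioxolan-4-yl]hept-5-en-1-yn-3-ol
Product: 15 (1Z,3S,5Z)-6-[(4R)-2,2-dimethyl-1,3-dioxolan-4-yl]-1-iodo-2-methylhepta-1,5-dien-3-ol, via alkenylmagnesium alkoxide 14 (not isolated)
Conditions: MeMgBr (4 equiv), CuI (0.2 equiv), Et2O–THF, −10 °C to rt; then I2, −40 to 0 °C
Reagents that add atoms: methylmagnesium bromide, C[Mg]Br; iodine, II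
Why: Copper-catalysed anti-carbomagnesiation of the propargylic magnesium alkoxide puts the methyl group on C4 and magnesium on C5 cis to the alkoxide through a five-membered chelate, and iodinolysis with retention should give the Z-alkenyl iodide (iodine cis to C3).

Step 9
Reactants: 15 iodo dienol
Product: 16 (1Z,3S,5Z)-6-[(4R)-2,2-dimethyl-1,3-dioxolan-4-yl]-1-iodo-2-methylhepta-1,5-dien-3-yl acetate
Conditions: Ac2O, pyridine, DMAP (cat.), CH2Cl2, 0 °C to rt
Reagents that add atoms: acetic anhydride, CC(=O)OC(C)=O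
Why: DMAP-catalysed acetylation of the only free hydroxyl installs the C3 acetate of the target once all strongly basic steps are over.

Step 10
Reactants: 16 acetonide acetate
Product: 17 (1Z,3S,5Z,7R)-7,8-dihydroxy-1-iodo-2,6-dimethylocta-1,5-dien-3-yl acetate
Conditions: AcOH–H2O (4:1), 40 °C
Reagents that add atoms: none
Why: Acid-catalysed hydrolysis of the terminal acetonide should free the C8/C9 diol while the acetate and the alkenyl iodide tolerate aqueous acetic acid.

Step 11
Reactants: 17 diol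
Product: 18 (1Z,3S,5Z,7R)-1-iodo-2,6-dimethyl-7,8-bis(triethylsilyloxy)octa-1,5-dien-3-yl acetate
Conditions: Et3SiCl, imidazole, DMAP (cat.), DMF, 0 °C to rt
Reagents that add atoms: chlorotriethylsilane, CC[Si](Cl)(CC)CC
Why: Silylation of both hydroxyls prepares the selective oxidative unmasking of the primary position in step 12.

Step 12
Reactants: 18 bis(triethylsilyl) ether
Product: 19 (1Z,3S,5Z,7R)-1-iodo-2,6-dimethyl-8-oxo-7-(triethylsilyloxy)octa-1,5-dien-3-yl acetate
Conditions: (COCl)2, DMSO, CH2Cl2, −78 to −30 °C; then i-Pr2NEt, −78 to −20 °C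
Reagents that add atoms: none
Why: Swern oxidation applied directly to the bis-silyl ether should cleave and oxidise only the primary triethylsilyl ether, giving the α-silyloxy aldehyde (C8) with the C9 ether intact.

Step 13
Reactants: 20 (2Z)-but-2-ene-1,4-diol
Product: 21 (2Z)-1,4-bis(triethylsilyloxy)but-2-ene
Conditions: Et3SiCl, imidazole, CH2Cl2, 0 °C to rt
Reagents that add atoms: chlorotriethylsilane, CC[Si](Cl)(CC)CC
Why: Routine bis-silylation of a primary diol.

Step 14
Reactants: 21 (2Z)-1,4-bis(triethylsilyloxy)but-2-ene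
Product: 23 2-(triethylsilyloxy)acetaldehyde, via ozonide 22 (not isolated)
Conditions: O3, CH2Cl2, −78 °C; then PPh3, −78 °C to rt
Reagents that add atoms: ozone, [O-][O+]=O
Why: Ozonolysis with reductive work-up should cut the symmetrical alkene into two molecules of the aldehyde.

Step 15
Reactants: 23 2-(triethylsilyloxy)acetaldehyde; 24 methyl acrylate
Product: 25 methyl 3-hydroxy-2-methylidene-4-(triethylsilyloxy)butanoate (racemic)
Conditions: DABCO (0.5 equiv), neat, rt
Reagents that add atoms: none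
Why: Morita–Baylis–Hillman reaction joins C6–C7 to the acrylate unit C11–C13; the stereocentre formed is erased in step 16.

Step 16
Reactants: 25 Morita–Baylis–Hillman adduct
Product: 26 methyl (2Z)-2-(bromomethyl)-4-(triethylsilyloxy)but-2-enoate
Conditions: NBS, Me2S, CH2Cl2, 0 °C to rt
Reagents that add atoms: N-bromosuccinimide, O=C1CCC(=O)N1Br
Why: Corey–Kim-type activation of the allylic alcohol and SN2' delivery of bromide should give the thermodynamically preferred Z-2-(bromomethyl)enoate (CH2OSi trans to the ester).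

Step 17
Reactants: 19 α-silyloxy aldehyde; 26 methyl (2Z)-2-(bromomethyl)-4-(triethylsilyloxy)but-2-enoate
Product: 28 methyl (3S,4S,5R,6Z,9S,10Z)-9-acetoxy-4-hydroxy-11-iodo-6,10-dimethyl-2-methylidene-5-(triethylsilyloxy)-3-[(triethylsilyloxy)methyl]undeca-6,10-dienoate, via allylindium bromide 27 (not isolated)
Conditions: In (powder), DMF, 0 °C to rt; aq. NaH2PO4/Na2HPO4 (pH 7)
Reagents that add atoms: none
Why: Indium-mediated Barbier allylation, in which the Z-allylindium reacts through a chair transition state (syn relation of the C8 hydroxyl and the C6 arm) on the Felkin–Anh face of the α-silyloxy aldehyde (C8/C9 anti), should set C7 (S) and C8 (S) from C9.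

Step 18
Reactants: 29 (2E)-2-methylbut-2-en-1-ol
Product: 30 [(2R,3R)-2,3-dimethyloxiran-2-yl]methanol
Conditions: Ti(OiPr)4 (cat.), D-(−)-diethyl tartrate (cat.), t-BuOOH, 4 Å molecular sieves, CH2Cl2, −20 °C
Reagents that add atoms: tert-butyl hydroperoxide, CC(C)(C)OO
Why: Katsuki–Sharpless asymmetric epoxidation with the D-(−)-tartrate (the L-(+)-tartrate gives 2S,3S) should deliver oxygen to the face that gives the (2R,3R)-epoxy alcohol, setting both epoxide centres of the side chain.

Step 19
Reactants: 30 [(2R,3R)-2,3-dimethyloxiran-2-yl]methanol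
Product: 31 (2S,3R)-2,3-dimethyloxirane-2-carboxylic acid
Conditions: RuCl3·xH2O (cat.), NaIO4, CCl4–MeCN–H2O, rt
Reagents that add atoms: sodium periodate, [Na+].[O-]I(=O)(=O)=O
Why: RuO4 generated in the flask oxidises the primary alcohol to the acid without opening the epoxide; the C2 descriptor changes from R to S only through the change in priorities.

Step 20
Reactants: 28 C8 alcohol; 31 (2S,3R)-2,3-dimethyloxirane-2-carboxylic acid
Product: 33 methyl (3S,4S,5R,6Z,9S,10Z)-9-acetoxy-4-{[(2S,3R)-2,3-dimethyloxirane-2-carbonyl]oxy}-11-iodo-6,10-dimethyl-2-methylidene-5-(triethylsilyloxy)-3-[(triethylsilyloxy)methyl]undeca-6,10-dienoate, via mixed anhydride 32 (not isolated)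
Conditions: 2,4,6-Cl3C6H2COCl, Et3N, toluene, rt; then 28, DMAP, rt to 40 °C
Reagents that add atoms: none
Why: Yamaguchi esterification should transfer the hindered epoxy acyl group through the acylpyridinium to the only free hydroxyl (C8), C9 being silylated, with no stereocentre touched.

Step 21
Reactants: 33 epoxy ester
Product: 34 methyl (3R,4S,5R,6Z,9S,10Z)-9-acetoxy-4-{[(2S,3R)-2,3-dimethyloxirane-2-carbonyl]oxy}-3-formyl-11-iodo-6,10-dimethyl-2-methylidene-5-(triethylsilyloxy)undeca-6,10-dienoate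
Conditions: (COCl)2, DMSO, CH2Cl2, −78 to −40 °C; then i-Pr2NEt, −78 °C; cold aq. NaH2PO4/Na2HPO4 (pH 7)
Reagents that add atoms: none
Why: Swern oxidation performed directly on the primary triethylsilyl ether should give the C6 aldehyde without ever freeing a γ-hydroxy ester that could lactonise, and Hünig's base at −78 °C limits enolisation at C7.

Step 22
Reactants: 34 iodo aldehyde
Product: 36 (3aS,4S,5R,6Z,9S,10Z,11aR)-9-acetoxy-6,10-dimethyl-3-methylidene-2-oxo-5-(triethylsilyloxy)-2,3,3a,4,5,8,9,11a-octahydrocyclodeca[b]furan-4-yl (2S,3R)-2,3-dimethyloxirane-2-carboxylate, via ten-membered hydroxy ester 35 (not isolated)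
Conditions: CrCl2 (20 equiv), NiCl2 (0.2 equiv), DMSO–THF (3:1), 0.002 M, slow addition, rt; then 40 °C
Reagents that add atoms: none
Why: NiCl2 is reduced by CrCl2 to zerovalent nickel, which inserts into the C5–I bond with retention of the Z geometry; transmetallation to trivalent chromium gives an alkenylchromium that adds to the C6 aldehyde (Nozaki–Hiyama–Kishi macrocyclisation, a known way to close medium carbocycles), and the C6 chromium alkoxide then attacks the C12 methyl ester and expels methoxide. The ten-membered carbocycle closes by a 10-exo-trig addition to the C6 carbonyl and the γ-lactone by a 5-exo-trig acyl substitution at C12. The new stereocentre C6 (R) is controlled by C7: the alkenyl group should attack the Felkin–Anh face anti to the C7–C8 bond with the acrylate branch next to the carbonyl oxygen, which is also the 1,3-anti mode with respect to the C8 acyloxy group, and this epimer leads to the trans-fused lactone. The step needs chemoselectivity for the aldehyde over three esters, the epoxide and the enoate (alkenylchromium reagents add only to aldehydes at room temperature), ring closure over oligomerisation (high dilution and the two Z alkenes, which fold the chain into the shape of the cis,cis-cyclodecadiene) and integrity of the enolisable C7 centre (neutral aprotic medium).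

Step 23
Reactants: 36 silylated lactone
Product: 37 (3aS,4S,5R,6Z,9S,10Z,11aR)-9-acetoxy-5-hydroxy-6,10-dimethyl-3-methylidene-2-oxo-2,3,3a,4,5,8,9,11a-octahydrocyclodeca[b]furan-4-yl (2S,3R)-2,3-dimethyloxirane-2-carboxylate
Conditions: HF·pyridine, pyridine, THF, 0 °C to rt
Reagents that add atoms: none
Why: Buffered fluoride cleavage of the secondary silyl ether should free the C9 hydroxyl and leave the epoxide, the esters and the α-methylene lactone intact.

**Compound list**

1 | 3-chloropropanoyl chloride | ClCCC(Cl)=O | starting material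
2 | bis(trimethylsilyl)acetylene | C[Si](C)(C)C#C[Si](C)(C)C | starting material
3 | 5-chloro-1-(trimethylsilyl)pent-1-yn-3-one | C[Si](C)(C)C#CC(=O)CCCl | intermediate
4 | (3S)-5-chloro-1-(trimethylsilyl)pent-1-yn-3-ol | C[Si](C)(C)C#C[C@@H](O)CCCl | intermediate
5 | (3S)-3-(tert-butyldimethylsilyloxy)-5-chloro-1-(trimethylsilyl)pent-1-yne | C[Si](C)(C)C#C[C@@H](O[Si](C)(C)C(C)(C)C)CCCl | intermediate
6 | (3S)-3-(tert-butyldimethylsilyloxy)-5-iodo-1-(trimethylsilyl)pent-1-yne (not isolated) | C[Si](C)(C)C#C[C@@H](O[Si](C)(C)C(C)(C)C)CCI | intermediate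
7 | [(3S)-3-(tert-butyldimethylsilyloxy)-5-(trimethylsilyl)pent-4-yn-1-yl]triphenylphosphonium iodide | C[Si](C)(C)C#C[C@@H](O[Si](C)(C)C(C)(C)C)CC[P+](c1ccccc1)(c1ccccc1)c1ccccc1.[I-] | intermediate
8 | methyl (4S)-2,2-dimethyl-1,3-dioxolane-4-carboxylate | COC(=O)[C@@H]1COC(C)(C)O1 | starting material
9 | (4S)-N-methoxy-N,2,2-trimethyl-1,3-dioxolane-4-carboxamide (not isolated) | CON(C)C(=O)[C@@H]1COC(C)(C)O1 | intermediate
10 | 1-[(4S)-2,2-dimethyl-1,3-dioxolan-4-yl]ethan-1-one | CC(=O)[C@@H]1COC(C)(C)O1 | intermediate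
11 | [(3S)-3-(tert-butyldimethylsilyloxy)-5-(trimethylsilyl)pent-4-yn-1-ylidene]triphenylphosphorane (not isolated) | C[Si](C)(C)C#C[C@@H](O[Si](C)(C)C(C)(C)C)CC=P(c1ccccc1)(c1ccccc1)c1ccccc1 | intermediate
12 | (4R)-4-[(2Z,5S)-5-(tert-butyldimethylsilyloxy)-7-(trimethylsilyl)hept-2-en-6-yn-2-yl]-2,2-dimethyl-1,3-dioxolane | C[Si](C)(C)C#C[C@@H](O[Si](C)(C)C(C)(C)C)C/C=C(/C)[C@@H]1COC(C)(C)O1 | intermediate
13 | (3S,5Z)-6-[(4R)-2,2-dimethyl-1,3-dioxolan-4-yl]hept-5-en-1-yn-3-ol | C#C[C@@H](O)C/C=C(/C)[C@@H]1COC(C)(C)O1 | intermediate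
14 | bromomagnesium alkoxide of the (1Z)-alkenylmagnesium bromide formed from 13, magnesium on C5 cis to C3 (not isolated) | Br[Mg]/C=C(/C)[C@@H](O[Mg]Br)C/C=C(/C)[C@@H]1COC(C)(C)O1 | intermediate
15 | (1Z,3S,5Z)-6-[(4R)-2,2-dimethyl-1,3-dioxolan-4-yl]-1-iodo-2-methylhepta-1,5-dien-3-ol | I/C=C(/C)[C@@H](O)C/C=C(/C)[C@@H]1COC(C)(C)O1 | intermediate
16 | (1Z,3S,5Z)-6-[(4R)-2,2-dimethyl-1,3-dioxolan-4-yl]-1-iodo-2-methylhepta-1,5-dien-3-yl acetate | I/C=C(/C)[C@@H](OC(C)=O)C/C=C(/C)[C@@H]1COC(C)(C)O1 | intermediate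
17 | (1Z,3S,5Z,7R)-7,8-dihydroxy-1-iodo-2,6-dimethylocta-1,5-dien-3-yl acetate | I/C=C(/C)[C@@H](OC(C)=O)C/C=C(/C)[C@@H](O)CO | intermediate
18 | (1Z,3S,5Z,7R)-1-iodo-2,6-dimethyl-7,8-bis(triethylsilyloxy)octa-1,5-dien-3-yl acetate | I/C=C(/C)[C@@H](OC(C)=O)C/C=C(/C)[C@@H](O[Si](CC)(CC)CC)CO[Si](CC)(CC)CC | intermediate
19 | (1Z,3S,5Z,7R)-1-iodo-2,6-dimethyl-8-oxo-7-(triethylsilyloxy)octa-1,5-dien-3-yl acetate | I/C=C(/C)[C@@H](OC(C)=O)C/C=C(/C)[C@@H](O[Si](CC)(CC)CC)C=O | intermediate
20 | (2Z)-but-2-ene-1,4-diol | OC/C=C\CO | starting material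
21 | (2Z)-1,4-bis(triethylsilyloxy)but-2-ene | CC[Si](CC)(CC)OC/C=C\CO[Si](CC)(CC)CC | intermediate
22 | 3,5-bis[(triethylsilyloxy)methyl]-1,2,4-trioxolane (not isolated) | CC[Si](CC)(CC)OCC1OOC(CO[Si](CC)(CC)CC)O1 | intermediate
23 | 2-(triethylsilyloxy)acetaldehyde | CC[Si](CC)(CC)OCC=O | intermediate
24 | methyl acrylate | C=CC(=O)OC | starting material
25 | methyl 3-hydroxy-2-methylidene-4-(triethylsilyloxy)butanoate (racemic) | COC(=O)C(=C)C(O)CO[Si](CC)(CC)CC | intermediate
26 | methyl (2Z)-2-(bromomethyl)-4-(triethylsilyloxy)but-2-enoate | COC(=O)/C(CBr)=C/CO[Si](CC)(CC)CC | intermediate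
27 | allylindium dibromide from 26, indium on C13, alkene geometry as in 26 (not isolated) | COC(=O)/C(C[In](Br)Br)=C/CO[Si](CC)(CC)CC | intermediate
28 | methyl (3S,4S,5R,6Z,9S,10Z)-9-acetoxy-4-hydroxy-11-iodo-6,10-dimethyl-2-methylidene-5-(triethylsilyloxy)-3-[(triethylsilyloxy)methyl]undeca-6,10-dienoate | I/C=C(/C)[C@@H](OC(C)=O)C/C=C(/C)[C@@H](O[Si](CC)(CC)CC)[C@@H](O)[C@@H](C(=C)C(=O)OC)CO[Si](CC)(CC)CC | intermediate
29 | (2E)-2-methylbut-2-en-1-ol | C/C=C(\C)CO | starting material
30 | [(2R,3R)-2,3-dimethyloxiran-2-yl]methanol | OC[C@@]1(C)O[C@@H]1C | intermediate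
31 | (2S,3R)-2,3-dimethyloxirane-2-carboxylic acid | OC(=O)[C@@]1(C)O[C@@H]1C | intermediate
32 | (2S,3R)-2,3-dimethyloxirane-2-carboxylic 2,4,6-trichlorobenzoic anhydride (not isolated) | O=C(OC(=O)[C@@]1(C)O[C@@H]1C)c1c(Cl)cc(Cl)cc1Cl | intermediate
33 | methyl (3S,4S,5R,6Z,9S,10Z)-9-acetoxy-4-{[(2S,3R)-2,3-dimethyloxirane-2-carbonyl]oxy}-11-iodo-6,10-dimethyl-2-methylidene-5-(triethylsilyloxy)-3-[(triethylsilyloxy)methyl]undeca-6,10-dienoate | I/C=C(/C)[C@@H](OC(C)=O)C/C=C(/C)[C@@H](O[Si](CC)(CC)CC)[C@@H](OC(=O)[C@@]1(C)O[C@@H]1C)[C@@H](C(=C)C(=O)OC)CO[Si](CC)(CC)CC | intermediate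
34 | methyl (3R,4S,5R,6Z,9S,10Z)-9-acetoxy-4-{[(2S,3R)-2,3-dimethyloxirane-2-carbonyl]oxy}-3-formyl-11-iodo-6,10-dimethyl-2-methylidene-5-(triethylsilyloxy)undeca-6,10-dienoate | I/C=C(/C)[C@@H](OC(C)=O)C/C=C(/C)[C@@H](O[Si](CC)(CC)CC)[C@@H](OC(=O)[C@@]1(C)O[C@@H]1C)[C@@H](C(=C)C(=O)OC)C=O | intermediate
35 | methyl 2-[(1S,2R,3Z,5S,7Z,9R,10S)-5-acetoxy-10-{[(2S,3R)-2,3-dimethyloxirane-2-carbonyl]oxy}-2-hydroxy-4,8-dimethyl-9-(triethylsilyloxy)cyclodeca-3,7-dien-1-yl]prop-2-enoate, formed as its chromium alkoxide (not isolated) | O[C@@H]1/C=C(/C)[C@@H](OC(C)=O)C/C=C(/C)[C@@H](O[Si](CC)(CC)CC)[C@@H](OC(=O)[C@@]2(C)O[C@@H]2C)[C@H]1C(=C)C(=O)OC | intermediate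
36 | (3aS,4S,5R,6Z,9S,10Z,11aR)-9-acetoxy-6,10-dimethyl-3-methylidene-2-oxo-5-(triethylsilyloxy)-2,3,3a,4,5,8,9,11a-octahydrocyclodeca[b]furan-4-yl (2S,3R)-2,3-dimethyloxirane-2-carboxylate | C=C1C(=O)O[C@@H]2/C=C(/C)[C@@H](OC(C)=O)C/C=C(/C)[C@@H](O[Si](CC)(CC)CC)[C@@H](OC(=O)[C@@]3(C)O[C@@H]3C)[C@@H]12 | intermediate
37 | (3aS,4S,5R,6Z,9S,10Z,11aR)-9-acetoxy-5-hydroxy-6,10-dimethyl-3-methylidene-2-oxo-2,3,3a,4,5,8,9,11a-octahydrocyclodeca[b]furan-4-yl (2S,3R)-2,3-dimethyloxirane-2-carboxylate (CNP0299903.2) | C=C1C(=O)O[C@@H]2/C=C(/C)[C@@H](OC(C)=O)C/C=C(/C)[C@@H](O)[C@@H](OC(=O)[C@@]3(C)O[C@@H]3C)[C@@H]12 | target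

**Step count and risk**

Total: 23 steps. Longest linear sequence: 16 steps (steps 1–4, 6–12, 17, 20–23).

The three steps most likely to fail:

Step 22. The ten-membered transition state may override the acyclic Felkin–Anh preference, so that the alkenylchromium attacks the wrong face of the C6 aldehyde. The fallback sets out from 34 and returns at 36, and it moves the control of C6 from the C–C bond formation to a ketone reduction. The chromium-mediated closure is quenched cold with aq. NH4Cl before lactonisation, so that hydroxy ester 35 and its C6 epimer, the (6S)-hydroxy ester F1, are isolated together. Dess–Martin oxidation converges both on the ten-membered C6 ketone F2. A reagent-controlled Corey–Bakshi–Shibata reduction (the (R)-oxazaborolidine with catecholborane, if the alkenyl arm acts as the large group, so that hydride reaches the Si face of C6) should then give 35 alone, which is closed to 36 with catalytic pyridinium p-toluenesulfonate in benzene.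

Step 21. The amine base may enolise the new aldehyde at C7, which moves the C11=C13 alkene into conjugation or epimerises C7. The fallback sets out from 33 and returns at 34 and avoids any amine base at the aldehyde stage. The primary silyl ether alone is cleaved with HF·pyridine buffered with pyridine in THF at 0 °C to the primary alcohol F3. F3 is oxidised at once with Dess–Martin periodinane and NaHCO3 in CH2Cl2.

Step 17. The syn or Felkin–Anh selectivity may erode in the open indium medium, or the new C8 hydroxyl may close onto C12 under the Lewis-acidic indium salts. The fallback sets out from 25 (with aldehyde 19) and returns at 28, and it replaces the Barbier reaction by an allylboration. Adduct 25 is acetylated (Ac2O, pyridine) to the allylic acetate F4. F4 is borylated with B2pin2 and Pd2(dba)3 to the allylboronate F5, which has boron on C13 and the alkene geometry of 26. F5 is added to 19 under Sc(OTf)3 catalysis at −78 °C through a closed six-membered transition state, so that the syn C7/C8 relation follows from the alkene geometry and the facial choice from C9; aqueous work-up should give 28.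

Further compounds
F1 | step 22 | methyl 2-[(1S,2S,3Z,5S,7Z,9R,10S)-5-acetoxy-10-{[(2S,3R)-2,3-dimethyloxirane-2-carbonyl]oxy}-2-hydroxy-4,8-dimethyl-9-(triethylsilyloxy)cyclodeca-3,7-dien-1-yl]prop-2-enoate (C6 epimer of 35) | O[C@H]1/C=C(/C)[C@@H](OC(C)=O)C/C=C(/C)[C@@H](O[Si](CC)(CC)CC)[C@@H](OC(=O)[C@@]2(C)O[C@@H]2C)[C@H]1C(=C)C(=O)OC
F2 | step 22 | ten-membered C6 ketone of 35 (2-oxocyclodeca-3,7-dienyl acrylate, other centres as in 35) | O=C1/C=C(/C)[C@@H](OC(C)=O)C/C=C(/C)[C@@H](O[Si](CC)(CC)CC)[C@@H](OC(=O)[C@@]2(C)O[C@@H]2C)[C@H]1C(=C)C(=O)OC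
F3 | step 21 | methyl (3S,4S,5R,6Z,9S,10Z)-9-acetoxy-4-{[(2S,3R)-2,3-dimethyloxirane-2-carbonyl]oxy}-3-(hydroxymethyl)-11-iodo-6,10-dimethyl-2-methylidene-5-(triethylsilyloxy)undeca-6,10-dienoate | I/C=C(/C)[C@@H](OC(C)=O)C/C=C(/C)[C@@H](O[Si](CC)(CC)CC)[C@@H](OC(=O)[C@@]1(C)O[C@@H]1C)[C@@H](C(=C)C(=O)OC)CO
F4 | step 17 | methyl 3-acetoxy-2-methylidene-4-(triethylsilyloxy)butanoate (racemic) | COC(=O)C(=C)C(OC(C)=O)CO[Si](CC)(CC)CC
F5 | step 17 | methyl (2E)-2-[(4,4,5,5-tetramethyl-1,3,2-dioxaborolan-2-yl)methyl]-4-(triethylsilyloxy)but-2-enoate | COC(=O)/C(CB1OC(C)(C)C(C)(C)O1)=C/CO[Si](CC)(CC)CC
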